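In larch at 6.00 min, 45.9% of the charge was still neither target nor side product, and I reckoned with that leftover, L, rather than with what had been made.

| flask | starting material | partner | reagent | remark | time |
|---|---|---|---|---|---|
| larch | 0.085 M | 1 equiv | 2 equiv | run made earlier |  |
| elm | 0.057 M | 1 equiv | 2 equiv | run made earlier |  |
| birch | 0.13 M | 1 equiv | 2 equiv | run made earlier |  |
| ash | 0.085 M | 1.5 equiv | 2 equiv | run made earlier |  |
| spring | 0.085 M | 1.00 equiv | 2.00 equiv | a single well-mixed tank run continuously and read at steady state, 6.0 min in it on average |  |
| summer | 0.085 M | 1.00 equiv | 2.00 equiv | a closed flask charged with all of it at once and left for 6.0 min | 6.0 min |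
| winter | 0.085 M | 1.00 equiv (fed, over 6.00 min) | 2.00 equiv | a stirred flask in which partner is dosed at a steady rate over 6.00 min without added volume, worked up at 6.0 min | 6.0 min |
| noon | 0.085 M | 1.00 equiv | 2.00 equiv (fed, over 6.00 min) | a stirred flask in which reagent is dosed at a steady rate over 6.00 min without added volume, worked up at 6.0 min | 6.0 min |

- larch (time / min: target / %, side product / %): 0.833: 3.0, 0.4; 1.50: 8.5, 2.0; 2.50: 15.6, 8.1; 3.00: 17.5, 11.6; 4.00: 20.9, 19.1; 5.00: 22.2, 25.7; 6.00: 22.6, 31.5
- elm (time / min: target / %, side product / %): 0.417: 0.4, 0; 1.00: 2.3, 0.4; 2.00: 7.1, 2.4; 3.00: 11.9, 5.5; 4.00: 15.7, 9.4; 6.00: 19.8, 18.3; 8.00: 21.2, 26.9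
- birch (time / min: target / %, side product / %): 1.00: 9.0, 2.7; 2.00: 19.0, 12.7; 3.00: 22.1, 23.3; 4.00: 23.2, 33.9; 5.00: 23.6, 41.0; 6.00: 23.4, 47.7; 8.00: 22.8, 57.2
- ash (time / min: target / %, side product / %): 0.500: 1.2, 0.1; 1.00: 5.5, 1.1; 2.00: 13.4, 5.9; 4.00: 18.3, 20.3; 8.00: 16.6, 42.5

(scatter of a reading: 0.3 percentage points)

1. the set-up with the highest share of target in all that became target or side product, at the outlet or at the end ("none" if the first two lie within 2 percentage points) (spring / summer / winter / noon / none)
2. share of target in all that became target or side product, at the outlet or at the end, spring
3. share of target in all that became target or side product, at the outlet or at the end, summer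
4. share of target in all that became target or side product, at the outlet or at the end, winter
5. share of target in all that became target or side product, at the outlet or at the end, noon

- percentages count the starting material that a species holds: one side product counts as two
- the stated concentrations are those of everything mixed, before any reaction; amounts are the same in each set-up
- the feed brings no volume worth counting
- the earlier runs were made in a closed, stirred flask

Side product rose while target and leftover stood together, so I tried its rate as k[target][leftover]. Between 5.00 min and 6.00 min, larch gave a reading of k = 3.11 M⁻¹ min⁻¹, at a mean L of 49.0%.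

I turned concentration first. By hand, k should hold while side product per target follows [starting material]. The late readings gave 3.23 M⁻¹ min⁻¹ in elm and 3.41 M⁻¹ min⁻¹ in birch.

Partner came next. By hand, it should leave k alone, and ash read 3.66 M⁻¹ min⁻¹ over its wider interval.

Then I turned the vessel. I defined the side number as 2·k·[starting material as charged]·time, a Damköhler number, which came to 3.17. In a steady tank, target and side product leave together, so side product per target is N·L and the share is 1/(1 + N·L).

Larch lost 0.0620 min⁻¹ of its charge late on. Taking that rate for spring, I reckoned L = 62.8% and a share of 33.4%. Summer repeats larch, at 41.8%. By hand, dosing makes target appear later in the run, so I placed winter and noon above summer, without figures.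

The forecast gave 33.5% for spring, 41.8% for summer, 51% for winter, 50% for noon and best = none: “Winter and noon are within my envelope error, so none.”

The flask gave 32.2% in spring, 41.5% in summer, 51.2% in noon and 58.8% in winter, so the best was winter, higher than the rest. In the spring tank, the flask's share means 2.11 of side product per target, against the 1.99 I had reckoned as N·L.

    starting material + reagent → open intermediate (k = 0.0230 M⁻¹ s⁻¹)
    reagent + partner → second intermediate (k = 0.0900 M⁻¹ s⁻¹)
    open intermediate + second intermediate ⇌ target (K = 110 M⁻¹, k = 0.340 M⁻¹ s⁻¹)
    starting material + target → side product (k = 0.0660 M⁻¹ s⁻¹)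

In summer, the side step alone, other concentrations as charged, halves target in 2.1 min, faster than the first step alone halves starting material, in 3.0 min. On these forward half-lives, the side step runs 1.43 times as fast as the first step.

The readings stem from a simulated flask for substances that don't exist; scatter was added.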